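The synthesis rests on cutting the α-methylene-γ-lactone (ring atoms O, C6, C7, C11, C12) back to carbon dioxide, which delivers the carbonyl carbon C12 together with the ring oxygen. In one flask an alkenylboronate at C11 is carboxylated under copper catalysis (C11–C12) and the carboxylate then closes on a palladium π-allyl unit at C6 (O–C6), trans to C7. The step exploits the lactone carbonyl as latent CO2 and the allylic nature of C6, which adjoins the C4=C5 alkene of the ten-membered ring. The precursor is an open-chain skipped diene whose C7 carries the vinyl boronate and an allylic carbonate; the carbocycle is closed last by metathesis at C4=C5.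

Key step: step 12

Numbering: germacrane numbering of the target is used for all intermediates (lactone carbonyl C12, exocyclic methylene C13, methyl C14 on C10, methyl C15 on C4).
Abbreviations: pin = pinacolato; TMP = 2,2,6,6-tetramethylpiperidide; TRIP = 3,3′-bis(2,4,6-triisopropylphenyl)-1,1′-binaphthyl-2,2′-diyl hydrogen phosphate; (SIMes)CuCl = chloro[1,3-bis(2,4,6-trimethylphenyl)imidazolin-2-ylidene]copper; (IPr)CuCl = chloro[1,3-bis(2,6-diisopropylphenyl)imidazol-2-ylidene]copper.
Assumption: (S)-linalool and (E)-pent-2-en-4-yn-1-ol are taken as purchasable in the stated configuration; the sense of induction of the two chiral catalysts (steps 3 and 8) is assigned by analogy and would be checked on the first run, the other antipode being equally accessible.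

Step 1
Reactants: 1 (S)-linalool
Product: 3 (3S)-3,7-dimethyloct-6-ene-1,3-diol, via alkylborane 2 (not isolated)
Conditions: 9-BBN (1.3 equiv), THF, 0 °C to rt; then NaOH, H2O2, 0 °C
Reagents that add atoms: 9-BBN, B1C2CCCC1CCC2 (boron unit of 2 only); hydrogen peroxide, OO (hydroxyl oxygen of 3)
Why: Hydroboration–oxidation; the bulky borane adds anti-Markovnikov to the monosubstituted vinyl group only, the trisubstituted alkene is left, and the C10 centre comes unchanged from the chiral pool.

Step 2
Reactants: 3 (3S)-3,7-dimethyloct-6-ene-1,3-diol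
Product: 4 (3S)-3,7-dimethyl-1,3-bis(triethylsilyloxy)oct-6-ene
Conditions: TESOTf (2.5 equiv), 2,6-lutidine, CH2Cl2, −78 to 0 °C
Reagents that add atoms: triethylsilyl trifluoromethanesulfonate, CC[Si](CC)(CC)OS(=O)(=O)C(F)(F)F
Why: Silyl ether formation; the triflate silylates the tertiary as well as the primary hydroxyl, which prevents cyclisation of O10 onto the later epoxide and turns the primary oxygen into a latent aldehyde.

Step 3
Reactants: 4 (3S)-3,7-dimethyl-1,3-bis(triethylsilyloxy)oct-6-ene
Product: 5 (3S)-2,2-dimethyl-3-[(3S)-3-methyl-3,5-bis(triethylsilyloxy)pentyl]oxirane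
Conditions: L-fructose-derived Shi ketone (30 mol %), KHSO5 (as 2KHSO5·KHSO4·K2SO4), K2CO3, Bu4NHSO4, MeCN–CH2(OMe)2/aq. Na2B4O7 buffer, 0 °C
Reagents that add atoms: potassium peroxymonosulfate, [K+].[O-]S(=O)(=O)OO
Why: Shi asymmetric epoxidation; the chiral dioxirane attacks only the electron-rich trisubstituted alkene through a spiro transition state, so the catalyst antipode fixes C3 as S independently of the remote C10 centre.

Step 4
Reactants: 5 (3S)-2,2-dimethyl-3-[(3S)-3-methyl-3,5-bis(triethylsilyloxy)pentyl]oxirane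
Product: 6 (3S,6S)-2,6-dimethyl-6,8-bis(triethylsilyloxy)oct-1-en-3-ol
Conditions: Et2Al(TMP) (3 equiv, from LiTMP and Et2AlCl), toluene, 0 °C
Reagents that add atoms: none
Why: Aluminium amide-mediated isomerisation of an epoxide to an allylic alcohol; the amide removes a methyl proton syn to the aluminium-bound oxygen and the C4–O bond breaks, so the C3–O bond keeps its S configuration and the C4 isopropenyl group appears.

Step 5
Reactants: 6 (3S,6S)-2,6-dimethyl-6,8-bis(triethylsilyloxy)oct-1-en-3-ol
Product: 7 (3S,6S)-3-(tert-butyldimethylsilyloxy)-2,6-dimethyl-6,8-bis(triethylsilyloxy)oct-1-ene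
Conditions: TBSCl, imidazole, DMF, rt
Reagents that add atoms: tert-butyldimethylsilyl chloride, CC(C)(C)[Si](C)(C)Cl
Why: Standard silylation of the secondary allylic alcohol, needed so that only the C8 oxygen is oxidised in step 6 and acylated in step 9.

Step 6
Reactants: 7 (3S,6S)-3-(tert-butyldimethylsilyloxy)-2,6-dimethyl-6,8-bis(triethylsilyloxy)oct-1-ene
Product: 8 (3S,6S)-6-(tert-butyldimethylsilyloxy)-3,7-dimethyl-3-(triethylsilyloxy)oct-7-enal
Conditions: (COCl)2, DMSO, CH2Cl2, −78 to −40 °C; Et3N, to 0 °C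
Reagents that add atoms: none
Why: Swern oxidation of a primary triethylsilyl ether; the activated sulfonium species cleaves only the unhindered primary Si–O bond and oxidises that oxygen directly to the aldehyde, while the tertiary TES and secondary TBS ethers are inert.

Step 7
Reactants: 9 (E)-pent-2-en-4-yn-1-ol
Product: 10 4,4,5,5-tetramethyl-2-[(E)-pent-2-en-4-yn-1-yl]-1,3,2-dioxaborolane
Conditions: B2pin2, Pd(MeCN)4(BF4)2 (5 mol %), DMSO–MeOH, 50 °C
Reagents that add atoms: bis(pinacolato)diboron, CC1(C)OB(OC1(C)C)B1OC(C)(C)C(C)(C)O1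
Why: Palladium-catalysed borylation of an allylic alcohol; ionisation to the π-allyl complex and boryl transfer to the less hindered terminus should give the linear E allylboronate.

Step 8
Reactants: 8 (3S,6S)-6-(tert-butyldimethylsilyloxy)-3,7-dimethyl-3-(triethylsilyloxy)oct-7-enal; 10 4,4,5,5-tetramethyl-2-[(E)-pent-2-en-4-yn-1-yl]-1,3,2-dioxaborolane
Product: 11 (3R,4R,6S,9S)-9-(tert-butyldimethylsilyloxy)-3-ethynyl-6,10-dimethyl-6-(triethylsilyloxy)undeca-1,10-dien-4-ol
Conditions: 10 (1.5 equiv), (S)-TRIP (5 mol %), 4 Å MS, toluene, −30 °C; aqueous work-up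
Reagents that add atoms: none
Why: Chiral phosphoric acid-catalysed allylboration; the chair transition state with the γ-alkynyl group of the E boronate equatorial gives the 7,8-anti pair, and the catalyst antipode that delivers the allyl unit to the Si face of the aldehyde sets C8 as R and hence C7 as R.

Step 9
Reactants: 11 (3R,4R,6S,9S)-9-(tert-butyldimethylsilyloxy)-3-ethynyl-6,10-dimethyl-6-(triethylsilyloxy)undeca-1,10-dien-4-ol
Product: 12 (3R,4R,6S,9S)-9-(tert-butyldimethylsilyloxy)-3-ethynyl-6,10-dimethyl-6-(triethylsilyloxy)undeca-1,10-dien-4-yl 2-methylpropanoate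
Conditions: (i-PrCO)2O, Et3N, DMAP (cat.), CH2Cl2, 0 °C to rt
Reagents that add atoms: 2-methylpropanoic anhydride, CC(C)C(=O)OC(=O)C(C)C
Why: DMAP-catalysed acylation of the only free hydroxyl installs the isobutyrate of the target at C8 without touching a stereocentre.

Step 10
Reactants: 12 (3R,4R,6S,9S)-9-(tert-butyldimethylsilyloxy)-3-ethynyl-6,10-dimethyl-6-(triethylsilyloxy)undeca-1,10-dien-4-yl 2-methylpropanoate
Product: 13 (3R,4R,6S,9S)-9-(tert-butyldimethylsilyloxy)-6,10-dimethyl-3-[1-(4,4,5,5-tetramethyl-1,3,2-dioxaborolan-2-yl)ethenyl]-6-(triethylsilyloxy)undeca-1,10-dien-4-yl 2-methylpropanoate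
Conditions: (SIMes)CuCl (5 mol %), NaOt-Bu (5 mol %), B2pin2 (1.1 equiv), MeOH (2 equiv), THF, −20 to 0 °C
Reagents that add atoms: bis(pinacolato)diboron, CC1(C)OB(OC1(C)C)B1OC(C)(C)C(C)(C)O1
Why: Copper-catalysed α-selective protoboration of a terminal alkyne; syn borylcupration with the N-aryl carbene ligand should place boron on the internal carbon C11, which bears inductively withdrawing propargylic substituents, and methanol protonates the C13–Cu bond, while the unactivated alkenes do not react.

Step 11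
Reactants: 13 (3R,4R,6S,9S)-9-(tert-butyldimethylsilyloxy)-6,10-dimethyl-3-[1-(4,4,5,5-tetramethyl-1,3,2-dioxaborolan-2-yl)ethenyl]-6-(triethylsilyloxy)undeca-1,10-dien-4-yl 2-methylpropanoate; 14 tert-butyl prop-2-en-1-yl carbonate
Product: 15 (2E,4R,5R,7S,10S)-1-(tert-butoxycarbonyloxy)-10-(tert-butyldimethylsilyloxy)-7,11-dimethyl-4-[1-(4,4,5,5-tetramethyl-1,3,2-dioxaborolan-2-yl)ethenyl]-7-(triethylsilyloxy)dodeca-2,11-dien-5-yl 2-methylpropanoate
Conditions: 14 (5 equiv), second-generation Hoveyda–Grubbs catalyst (5 mol %), CH2Cl2, 40 °C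
Reagents that add atoms: none
Why: Olefin cross-metathesis; only the monosubstituted vinyl group on C7 is reactive, the two 1,1-disubstituted alkenes being inert, so the allylic carbonate arm (future C5 plus one sacrificial CH2) is attached as the E alkene.

Step 12
Reactants: 15 (2E,4R,5R,7S,10S)-1-(tert-butoxycarbonyloxy)-10-(tert-butyldimethylsilyloxy)-7,11-dimethyl-4-[1-(4,4,5,5-tetramethyl-1,3,2-dioxaborolan-2-yl)ethenyl]-7-(triethylsilyloxy)dodeca-2,11-dien-5-yl 2-methylpropanoate
Product: 17 (1R,3S,6S)-6-(tert-butyldimethylsilyloxy)-1-[(2R,3R)-2-ethenyl-4-methylidene-5-oxooxolan-3-yl]-3,7-dimethyl-3-(triethylsilyloxy)oct-7-en-1-yl 2-methylpropanoate, via potassium acrylate salt 16 (not isolated)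
Conditions: (IPr)CuCl (10 mol %), KOt-Bu (1.05 equiv), CO2 (1 atm), THF, 70 °C; then Pd(PPh3)4 (5 mol %), 40 °C, same flask
Reagents that add atoms: carbon dioxide, O=C=O; potassium tert-butoxide, CC(C)(C)[O-].[K+] (potassium of 16 only)
Why: Proposed new method: both halves are established reaction types (carbene–copper-catalysed carboxylation of alkenylboronic esters with CO2, and Tsuji–Trost allylic substitution by carboxylates), but their merger in one flask into a carboxylative lactonisation has not been shown. Mechanistically, tert-butoxide turns the C11–B bond into a borate, transmetallation gives a C11–copper alkenyl into which CO2 inserts (C11–C12 bond, salt 16), and zerovalent palladium then ionises the allylic carbonate to a C6–C5–CH2 π-allyl complex that the carboxylate oxygen captures at C6 (O–C6 bond). The γ-lactone closes in a 5-exo mode at the internal allyl terminus, the seven-membered alternative at the CH2 terminus being slower. The single new stereocentre C6 is controlled by the resident C7 centre: the allyl faces interconvert by π–σ–π exchange at the unsubstituted terminus and the product, itself an allylic ester, can re-ionise, so the more stable trans-disposed (6R) lactone should accumulate. The step needs carboxylation to precede any allyl transfer to the alkenyl metal, which is secured by adding the palladium catalyst only once the boronate is consumed and by the fact that intramolecular C-allylation would require a three-membered or trans-cyclopentene ring; the isobutyrate and silyl ethers should tolerate the borate-bound base.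

Step 13
Reactants: 17 (1R,3S,6S)-6-(tert-butyldimethylsilyloxy)-1-[(2R,3R)-2-ethenyl-4-methylidene-5-oxooxolan-3-yl]-3,7-dimethyl-3-(triethylsilyloxy)oct-7-en-1-yl 2-methylpropanoate
Product: 18 (1R,3S,6S)-1-[(2R,3R)-2-ethenyl-4-methylidene-5-oxooxolan-3-yl]-3,6-dihydroxy-3,7-dimethyloct-7-en-1-yl 2-methylpropanoate
Conditions: HF·pyridine, pyridine, THF, 0 °C to rt
Reagents that add atoms: none
Why: Fluoride-mediated desilylation; buffered HF·pyridine removes the tertiary TES and the allylic TBS ether without touching the α-methylene lactone, the allylic C6–O bond or the isobutyrate.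

Step 14
Reactants: 18 (1R,3S,6S)-1-[(2R,3R)-2-ethenyl-4-methylidene-5-oxooxolan-3-yl]-3,6-dihydroxy-3,7-dimethyloct-7-en-1-yl 2-methylpropanoate
Product: 19 CNP0163972.1, (3S,6R,7R,8R,10S)-3,10-dihydroxy-8-(2-methylpropanoyloxy)germacra-4(Z),11(13)-dien-12,6-olide
Conditions: second-generation Grubbs catalyst (10 mol %), 1,4-benzoquinone (20 mol %), toluene (1 mM), 80 °C
Reagents that add atoms: none
Why: Ring-closing metathesis; the catalyst loads at the vinyl group on C6 and closes on the 1,1-disubstituted C4 alkene, helped by the free allylic hydroxyl at C3, and the ten-membered ring should form as the less strained ring-cis isomer, which is the required 4Z alkene.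

Compound list
1 | (S)-linalool, (3S)-3,7-dimethylocta-1,6-dien-3-ol | C=C[C@@](C)(O)CCC=C(C)C | starting material
2 | (3R)-1-(9-borabicyclo[3.3.1]nonan-9-yl)-3,7-dimethyloct-6-en-3-ol (same spatial arrangement at C10 as 1; descriptor changes by priority only) | CC(C)=CCC[C@](C)(O)CCB1C2CCCC1CCC2 | intermediate (not isolated)
3 | (3S)-3,7-dimethyloct-6-ene-1,3-diol | CC(C)=CCC[C@](C)(O)CCO | intermediate
4 | (3S)-3,7-dimethyl-1,3-bis(triethylsilyloxy)oct-6-ene | CC(C)=CCC[C@](C)(O[Si](CC)(CC)CC)CCO[Si](CC)(CC)CC | intermediate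
5 | (3S)-2,2-dimethyl-3-[(3S)-3-methyl-3,5-bis(triethylsilyloxy)pentyl]oxirane | CC1(C)O[C@H]1CC[C@](C)(O[Si](CC)(CC)CC)CCO[Si](CC)(CC)CC | intermediate
6 | (3S,6S)-2,6-dimethyl-6,8-bis(triethylsilyloxy)oct-1-en-3-ol | C=C(C)[C@@H](O)CC[C@](C)(O[Si](CC)(CC)CC)CCO[Si](CC)(CC)CC | intermediate
7 | (3S,6S)-3-(tert-butyldimethylsilyloxy)-2,6-dimethyl-6,8-bis(triethylsilyloxy)oct-1-ene | C=C(C)[C@@H](O[Si](C)(C)C(C)(C)C)CC[C@](C)(O[Si](CC)(CC)CC)CCO[Si](CC)(CC)CC | intermediate
8 | (3S,6S)-6-(tert-butyldimethylsilyloxy)-3,7-dimethyl-3-(triethylsilyloxy)oct-7-enal | C=C(C)[C@@H](O[Si](C)(C)C(C)(C)C)CC[C@](C)(O[Si](CC)(CC)CC)CC=O | intermediate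
9 | (E)-pent-2-en-4-yn-1-ol | C#C/C=C/CO | starting material
10 | 4,4,5,5-tetramethyl-2-[(E)-pent-2-en-4-yn-1-yl]-1,3,2-dioxaborolane | C#C/C=C/CB1OC(C)(C)C(C)(C)O1 | intermediate
11 | (3R,4R,6S,9S)-9-(tert-butyldimethylsilyloxy)-3-ethynyl-6,10-dimethyl-6-(triethylsilyloxy)undeca-1,10-dien-4-ol | C=C(C)[C@@H](O[Si](C)(C)C(C)(C)C)CC[C@](C)(O[Si](CC)(CC)CC)C[C@@H](O)[C@@H](C#C)C=C | intermediate
12 | (3R,4R,6S,9S)-9-(tert-butyldimethylsilyloxy)-3-ethynyl-6,10-dimethyl-6-(triethylsilyloxy)undeca-1,10-dien-4-yl 2-methylpropanoate | C=C(C)[C@@H](O[Si](C)(C)C(C)(C)C)CC[C@](C)(O[Si](CC)(CC)CC)C[C@@H](OC(=O)C(C)C)[C@@H](C#C)C=C | intermediate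
13 | (3R,4R,6S,9S)-9-(tert-butyldimethylsilyloxy)-6,10-dimethyl-3-[1-(4,4,5,5-tetramethyl-1,3,2-dioxaborolan-2-yl)ethenyl]-6-(triethylsilyloxy)undeca-1,10-dien-4-yl 2-methylpropanoate | C=C(C)[C@@H](O[Si](C)(C)C(C)(C)C)CC[C@](C)(O[Si](CC)(CC)CC)C[C@@H](OC(=O)C(C)C)[C@@H](C(=C)B1OC(C)(C)C(C)(C)O1)C=C | intermediate
14 | tert-butyl prop-2-en-1-yl carbonate (allyl tert-butyl carbonate) | C=CCOC(=O)OC(C)(C)C | starting material
15 | (2E,4R,5R,7S,10S)-1-(tert-butoxycarbonyloxy)-10-(tert-butyldimethylsilyloxy)-7,11-dimethyl-4-[1-(4,4,5,5-tetramethyl-1,3,2-dioxaborolan-2-yl)ethenyl]-7-(triethylsilyloxy)dodeca-2,11-dien-5-yl 2-methylpropanoate | C=C(C)[C@@H](O[Si](C)(C)C(C)(C)C)CC[C@](C)(O[Si](CC)(CC)CC)C[C@@H](OC(=O)C(C)C)[C@@H](C(=C)B1OC(C)(C)C(C)(C)O1)/C=C/COC(=O)OC(C)(C)C | intermediate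
16 | potassium 2-[(2E,4R,5R,7S,10S)-1-(tert-butoxycarbonyloxy)-10-(tert-butyldimethylsilyloxy)-7,11-dimethyl-5-(2-methylpropanoyloxy)-7-(triethylsilyloxy)dodeca-2,11-dien-4-yl]prop-2-enoate | C=C(C)[C@@H](O[Si](C)(C)C(C)(C)C)CC[C@](C)(O[Si](CC)(CC)CC)C[C@@H](OC(=O)C(C)C)[C@@H](C(=C)C(=O)[O-])/C=C/COC(=O)OC(C)(C)C.[K+] | intermediate (not isolated)
17 | (1R,3S,6S)-6-(tert-butyldimethylsilyloxy)-1-[(2R,3R)-2-ethenyl-4-methylidene-5-oxooxolan-3-yl]-3,7-dimethyl-3-(triethylsilyloxy)oct-7-en-1-yl 2-methylpropanoate (trans lactone; 6R,7R,8R,10S,3S in target numbering) | C=C1C(=O)O[C@H](C=C)[C@H]1[C@H](OC(=O)C(C)C)C[C@@](C)(O[Si](CC)(CC)CC)CC[C@H](O[Si](C)(C)C(C)(C)C)C(C)=C | intermediate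
18 | (1R,3S,6S)-1-[(2R,3R)-2-ethenyl-4-methylidene-5-oxooxolan-3-yl]-3,6-dihydroxy-3,7-dimethyloct-7-en-1-yl 2-methylpropanoate | C=C1C(=O)O[C@H](C=C)[C@H]1[C@H](OC(=O)C(C)C)C[C@@](C)(O)CC[C@H](O)C(C)=C | intermediate
19 | CNP0163972.1, (3S,6R,7R,8R,10S)-3,10-dihydroxy-8-(2-methylpropanoyloxy)germacra-4(Z),11(13)-dien-12,6-olide | C=C1C(=O)O[C@@H]2/C=C(/C)[C@@H](O)CC[C@](C)(O)C[C@@H](OC(=O)C(C)C)[C@@H]12 | target

Total step count: 14.
Longest linear sequence: 13 steps (1 to 19 through steps 1–6 and 8–14; step 7 prepares the allylboronate in a side branch).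

Steps most likely to fail

Step 12 (labelled step). What may go wrong: the two catalytic cycles interfere in the shared flask, so that the alkenyl group is transferred to the allyl unit or the π-allyl complex decays by β-hydride elimination before a carboxylate is available. The fallback uses known chemistry only, sets out from 15 and comes back at 17. Compound 15 is carboxylated alone under the (IPr)CuCl/KOt-Bu/CO2 conditions and acidified, and the free 2-[(2E,4R,5R,7S,10S)-configured dodecadienyl]prop-2-enoic acid F1 is isolated. In a separate flask a conventional Tsuji–Trost lactonisation (Pd(PPh3)4, Et3N, THF) closes F1 to 17 under the same thermodynamic trans control.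

Step 10. What may go wrong: borylcupration with the opposite regiochemistry, which would place boron on the terminal carbon C13 and give the linear alkenylboronate. The fallback sets out from 12 and comes back at 13. Haloboration of the alkyne with B-iodo-9-BBN followed by protonolysis with acetic acid fixes the halogen on the internal carbon by mechanism and gives the (3S,4R,6S,9S)-3-(1-iodoethenyl) ester F2 (same spatial arrangement as 12; the descriptor at the branching carbon changes through iodine priority). Miyaura borylation of F2 (PdCl2(PPh3)2, PPh3, KOPh, B2pin2, toluene, 50 °C) then gives 13.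

Step 14. What may go wrong: oligomerisation in place of medium-ring closure, closure to the ring-trans alkene, or alkene migration induced by ruthenium hydride species. The fallback sets out from 18 and comes back at 19. The 3,10-diol is first tied into the seven-membered diisopropylsilylene F3 (i-Pr2Si(OTf)2, 2,6-lutidine, CH2Cl2), which folds the C1–C3 and C8–C10 arms toward each other. Ring-closing metathesis of F3 gives the bridged 3,10-O-diisopropylsilylene derivative of the target F4, and HF·pyridine releases 19.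

Further compounds
F1 | step 12 | 2-[(2E,4R,5R,7S,10S)-1-(tert-butoxycarbonyloxy)-10-(tert-butyldimethylsilyloxy)-7,11-dimethyl-5-(2-methylpropanoyloxy)-7-(triethylsilyloxy)dodeca-2,11-dien-4-yl]prop-2-enoic acid | C=C(C)[C@@H](O[Si](C)(C)C(C)(C)C)CC[C@](C)(O[Si](CC)(CC)CC)C[C@@H](OC(=O)C(C)C)[C@@H](C(=C)C(=O)O)/C=C/COC(=O)OC(C)(C)C
F2 | step 10 | (3S,4R,6S,9S)-9-(tert-butyldimethylsilyloxy)-3-(1-iodoethenyl)-6,10-dimethyl-6-(triethylsilyloxy)undeca-1,10-dien-4-yl 2-methylpropanoate | C=C(C)[C@@H](O[Si](C)(C)C(C)(C)C)CC[C@](C)(O[Si](CC)(CC)CC)C[C@@H](OC(=O)C(C)C)[C@@H](C(I)=C)C=C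
F3 | step 14 | 3,10-O-diisopropylsilylene derivative of 18 (seven-membered 1,3-dioxa-2-silepane bridging O3 and O10) | C=C1C(=O)O[C@H](C=C)[C@H]1[C@H](OC(=O)C(C)C)C[C@]2(C)CC[C@@H](C(C)=C)O[Si](C(C)C)(C(C)C)O2
F4 | step 14 | 3,10-O-diisopropylsilylene derivative of 19 | C=C1C(=O)O[C@@H]2/C=C(/C)[C@@H]3CC[C@](C)(O[Si](C(C)C)(C(C)C)O3)C[C@@H](OC(=O)C(C)C)[C@@H]12
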